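Two mirror-image substrates stand equal in a racemate, and both product rates carry the same free catalyst. Loading therefore cancels from their ratio, the selectivity factor, while the substrates stay equal. That is the bench rule: same ratio, same excess.

common to all: left-handed substrate 0.80 M; right-handed substrate 0.80 M
- green: partner 3 equiv; precatalyst 0.32 mol%; run made earlier
- violet: partner 3 equiv; precatalyst 0.5 mol%; run made earlier
- teal: partner 3 equiv; precatalyst 1.2 mol%; run made earlier
- noon: partner 3.00 equiv; precatalyst 1 mol%; time 2.5 h
- dawn: partner 3.00 equiv; precatalyst 0.25 mol%; time 2.5 h

| run | time / h | left-handed product / % | right-handed product / % |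
|---|---|---|---|
| green | 0.200 | 0 | 1.1 |
| green | 0.500 | 0 | 0 |
| green | 1.00 | 0 | 0 |
| green | 2.50 | 2.1 | 1.1 |
| violet | 0.200 | 0 | 0.7 |
| violet | 0.500 | 0 | 0.2 |
| violet | 1.00 | 0 | 0.4 |
| violet | 2.50 | 4.7 | 0.6 |
| teal | 0.667 | 0.6 | 0.9 |
| teal | 1.33 | 3.2 | 1.2 |
| teal | 2.00 | 6.9 | 2.5 |
| teal | 2.50 | 9.0 | 2.5 |

(standard deviation of a reading: 1 percentage point)

- free catalyst is single-handed; left-handed substrate and right-handed substrate are mirror images of each other, charged as a racemate, each of them at the stated concentration
- an excess is the difference of the two amounts in percent of their sum
- an excess is below zero if the other one leads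

1. the flask that ends with the higher excess of left-handed product over right-handed product in the product, or "neither" when 2 percentage points or less lies between them (noon / dawn / neither)
2. excess of left-handed product over right-handed product in the product at the end, noon
3. excess of left-handed product over right-handed product in the product at the end, dawn

Summed at 2.50 h over green, violet and teal, the readings give 15.8 % left-handed product and 4.20 % right-handed product. That is a ratio of 3.76, and each sum scatters by 1.7 percentage points.

Scaled by loading, this reckoning puts noon at 7.82 % and 2.08 %. These are percentages of both substrates together, so each counts double against its own charge. Noon is then reckoned to end at 0.880. This ratio of left-handed substrate left to right-handed substrate left, each as a part of its own charge, is the lean, and the rule stops where it leaves 1.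

Dawn, with less catalyst, is reckoned to end at 0.971. The square root of a lean serves as its mean over a run. The summed ratio already carries the earlier runs' own reckoned lean of 0.920 at their mean loading, so the selectivity factor reads 3.92. This reckoning then gives 57.3 % for noon and 58.9 % for dawn. The gap is 1.6 points, less than the margin, so the reckoning says neither.

The forecast also says neither, with 57 % for noon and 55 % for dawn, in the reverse order from this reckoning: “The excess is essentially unchanged with loading”. The flasks give neither, with 64.1 % for noon and 65.1 % for dawn.

    partner + free catalyst + left-handed substrate → free catalyst + left-handed product (k = 32.0 M⁻² h⁻¹)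
    partner + free catalyst + right-handed substrate → free catalyst + right-handed product (k = 6.70 M⁻² h⁻¹)
    free catalyst → spent catalyst B (k = 0.0290 h⁻¹)
    left-handed substrate ⇌ right-handed substrate (k = 0.310 h⁻¹)
    precatalyst → free catalyst (k = 0.140 h⁻¹)
    partner + free catalyst → spent catalyst A (k = 0.180 M⁻¹ h⁻¹)

Noon ends with a lean of 0.926, higher than the 0.880 reckoned. At 1.59 h in noon, the left-handed substrate has a half-life of 8.30 h by its product step, while the difference between the two substrates decays by their exchange with a half-life of 1.12 h, shorter. The neighbour of noon, the same flask with precatalyst at 0.4 mol%, comes to a lean of 0.949 when reckoned from its products. Its substrates stand at a lean of 0.969, and it ends with an excess of 64.9 %.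

All runs are calculated for an exercise, noise included.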